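The carbocycle C1–C6 is traced back to a 7-oxabicyclo[2.2.1]heptene whose oxygen bridge links C2 and C5. The feature exploited is the array C2–O, trans C3–OBz and C4=C5 beside the quaternary carbinol C1 that carries C7: exactly what anti SN2′ cleavage of the C5–O bond of such a bridge leaves. The key step, an enantioselective Diels–Alder reaction of furan with 2-bromoacrolein under the B-butyl oxazaborolidinone of N-tosyl-(R)-tryptophan, forms C1–C2 and C5–C6, closes the six-membered ring and sets C1, C2 and C5 in one operation. Its precursors are two flat, achiral molecules, furan and the α-bromo enal from acrolein. The endo bromide is later exchanged for the C1 oxygen with inversion.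

Key step: step 2

Numbering (target): C1 = C(OH)(CH2OBz), C2 = CH–OAc, C3 = CH–OBz, C4=C5, C6 = CH–OH, C7 = CH2OBz. These labels are used for all intermediates whenever positions are discussed; compound names carry their own locants.

Assumption (step 2): the oxazaborolidinone from (S)-tryptophan is taken to give the (2R) adduct series, as it does with cyclopentadiene, so the (R)-tryptophan catalyst is specified for (1S,2S,4S)-5. If the sense were the reverse, the antipodal catalyst would be used and nothing else would change.

Assumption (step 5): the antipode of the ferrocenyl diphosphine meant is the one that reinforces the substrate's own preference for C5–O cleavage. It is identified in a small trial with both antipodes.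

Step 1
Reactants: 1 acrolein
Product: 3 2-bromoacrolein, via 2,3-dibromopropanal 2 (not isolated)
Conditions: Br2 (1.0 equiv), CH2Cl2, −78 to 0 °C; then Et3N (1.05 equiv), 0 °C; distilled under reduced pressure, used fresh
Reagents that add atoms: bromine, BrBr
Why: Bromination–dehydrobromination, in which Br2 adds across the C=C bond and the amine then removes the acidic α-hydrogen and expels the β-bromide (E1cB-like elimination) to leave the α-bromo enal; no stereocentre is carried on.

Step 2
Reactants: 3 2-bromoacrolein; 4 furan
Product: 5 (1S,2S,4S)-2-bromo-7-oxabicyclo[2.2.1]hept-5-ene-2-carbaldehyde (CHO exo; Br endo)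
Conditions: (4R)-2-butyl-4-(1H-indol-3-ylmethyl)-3-(4-methylphenylsulfonyl)-1,3,2-oxazaborolidin-5-one (10 mol%, made beforehand from N-tosyl-(R)-tryptophan and BuB(OH)2 with azeotropic removal of water), furan (5 equiv), CH2Cl2, −78 °C; cold aq NaHCO3 quench, concentrated cold, used at once
Reagents that add atoms: none
Why: The boron Lewis acid binds the formyl oxygen of s-cis 3, the indole ring stacks over one face of the activated enal, and furan adds to the open face in a concerted but asynchronous suprafacial [4+2] cycloaddition. The closest known reaction type is the oxazaborolidinone-catalysed enantioselective Diels–Alder reaction of 2-haloacroleins with cyclopentadiene and with furan itself. The six-membered carbocycle, and with it the oxygen-bridged bicycle, closes by intermolecular [4+2] cycloaddition, the bonds C1–C2 and C5–C6 forming on the same face of each partner. C2 and C5 are tied to one another by the bridge and take their absolute sense from the enal face that the catalyst leaves open, while C1 follows from the formyl-exo, bromine-endo transition state that α-halo enals prefer. Furan is C2v-symmetric and so poses no regiochemical issue; what the step needs is enantiofacial and exo selectivity, secured by the catalyst and by the α-bromine respectively. The low temperature and cold work-up keep this reversible addition under kinetic control.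

Step 3
Reactants: 5 (1S,2S,4S)-2-bromo-7-oxabicyclo[2.2.1]hept-5-ene-2-carbaldehyde
Product: 7 (1S,2S,4S)-spiro[7-oxabicyclo[2.2.1]hept-5-ene-2,2'-oxirane] (oxirane O exo; oxirane CH2 endo), via bromohydrin 6 (not isolated)
Conditions: NaBH4, MeOH–THF, −20 to 0 °C; then 2 M aq NaOH, 0 °C to rt
Reagents that add atoms: none
Why: Borohydride 1,2-reduction of the aldehyde is followed by an intramolecular Williamson (halohydrin-to-epoxide) closure in which the exo C7 alkoxide attacks C1 anti to the endo C–Br bond, so C1 is inverted cleanly, its oxygen ending exo (cis to the bridge oxygen on C2) and C7 swinging endo.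

Step 4
Reactants: 7 (1S,2S,4S)-spiro[7-oxabicyclo[2.2.1]hept-5-ene-2,2'-oxirane]; 8 benzoic acid
Product: 9 [(1S,2S,4S)-2-hydroxy-7-oxabicyclo[2.2.1]hept-5-en-2-yl]methyl benzoate (OH exo; CH2OBz endo)
Conditions: BzOH (1.5 equiv), PhCO2Cs (20 mol%), DMF, 75 °C
Reagents that add atoms: benzoic acid (8), O=C(O)c1ccccc1
Why: Carboxylate opening of a 2,2-disubstituted oxirane by SN2 attack at the unsubstituted carbon C7 in a buffered medium, which leaves the C1–O bond and hence the C1 configuration untouched and places the acyl group on the thermodynamically preferred primary oxygen.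

Step 5
Reactants: 9 [(1S,2S,4S)-2-hydroxy-7-oxabicyclo[2.2.1]hept-5-en-2-yl]methyl benzoate; 8 benzoic acid
Product: 10 [(1S,2S,3R)-3-(benzoyloxy)-1,2-dihydroxycyclohex-4-en-1-yl]methyl benzoate (1-OH and 2-OH cis; 2-OH and 3-OBz trans)
Conditions: [Rh(cod)Cl]2 (2.5 mol%), 1-[2-(diphenylphosphino)ferrocenyl]ethyldi-tert-butylphosphine (PPF-PtBu2, matched antipode, 6 mol%), Bu4NI (20 mol%), BzOH (4 equiv), Et3N (2 equiv), THF, 80 °C, sealed vessel
Reagents that add atoms: benzoic acid (8), O=C(O)c1ccccc1
Why: Proposed new method: monovalent rhodium should bind the exo face of C3=C4 together with the bridge oxygen and insert into the allylic C5–O bond, the one remote from the crowded and inductively electron-poor C1, giving a rhodium allyl alkoxide that benzoic acid protonates, after which benzoate attacks C3 from the endo face, anti to the metal, in an SN2′ sense, setting C3–OBz trans to the retained C2–OH and moving the alkene to C4=C5; the closest known reaction type is the anti ring opening under [Rh(cod)Cl]2/PPF-PtBu2 of oxabenzonorbornadienes by carboxylates and, with added iodide, of non-benzo-fused 7-oxabicyclo[2.2.1]heptenes by phenols and amines, the new element being the pairing of a carboxylate with the non-benzylic bridge.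

Step 6
Reactants: 10 [(1S,2S,3R)-3-(benzoyloxy)-1,2-dihydroxycyclohex-4-en-1-yl]methyl benzoate
Product: 11 [(1S,2S,3R)-2-acetoxy-3-(benzoyloxy)-1-hydroxycyclohex-4-en-1-yl]methyl benzoate
Conditions: Ac2O (1.2 equiv), pyridine, 4-(dimethylamino)pyridine (5 mol%), CH2Cl2, 0 °C
Reagents that add atoms: acetic anhydride, CC(=O)OC(C)=O
Why: Nucleophile-catalysed O-acylation discriminates on steric grounds between the secondary C2 hydroxyl, which reacts, and the tertiary C1 hydroxyl, which does not at 0 °C, and prompt capping also blocks benzoyl migration from O3 to O2; no stereocentre is touched.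

Step 7
Reactants: 11 [(1S,2S,3R)-2-acetoxy-3-(benzoyloxy)-1-hydroxycyclohex-4-en-1-yl]methyl benzoate
Product: 12 [(1R,2S,3R,6S)-2-acetoxy-3-(benzoyloxy)-1,6-dihydroxycyclohex-4-en-1-yl]methyl benzoate (HY-N2634)
Conditions: SeO2 (1.0 equiv), moist 1,4-dioxane, 80 °C, stopped before full conversion
Reagents that add atoms: selenium dioxide, O=[Se]=O
Why: Riley allylic hydroxylation, in which SeO2 engages C4=C5 in an ene reaction, bonding to C4 (charge then builds at C5, away from the benzoate-bearing C3) and taking the C6 hydrogen aligned with the π bond, and the [2,3]-sigmatropic shift of the allylseleninic acid returns oxygen to C6 on the same face with C4=C5 restored, so that in the favoured half-chair (C2–OAc, C3–OBz and C7 equatorial, C1–OH axial), where the aligned hydrogen is the pseudoaxial one anti to C1–OH, the new C6–OH is set trans to C1–OH and cis to C3–OBz; the axial C4 hydroxylation of cholesteryl esters next to the ester-bearing carbon is the textbook parallel.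

Compound list
1 | acrolein | C=CC=O | starting material
2 | 2,3-dibromopropanal (racemic, not isolated) | O=CC(Br)CBr | intermediate
3 | 2-bromoacrolein | C=C(Br)C=O | intermediate
4 | furan | c1ccoc1 | starting material
5 | (1S,2S,4S)-2-bromo-7-oxabicyclo[2.2.1]hept-5-ene-2-carbaldehyde (CHO exo, Br endo) | C1=C[C@@H]2C[C@@](Br)(C=O)[C@H]1O2 | intermediate
6 | [(1S,2R,4S)-2-bromo-7-oxabicyclo[2.2.1]hept-5-en-2-yl]methanol (CH2OH exo, Br endo; not isolated) | C1=C[C@@H]2C[C@@](Br)(CO)[C@H]1O2 | intermediate
7 | (1S,2S,4S)-spiro[7-oxabicyclo[2.2.1]hept-5-ene-2,2'-oxirane] (oxirane O exo) | C1=C[C@@H]2C[C@@]3(OC3)[C@H]1O2 | intermediate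
8 | benzoic acid | O=C(O)c1ccccc1 | starting material
9 | [(1S,2S,4S)-2-hydroxy-7-oxabicyclo[2.2.1]hept-5-en-2-yl]methyl benzoate (OH exo) | C1=C[C@@H]2C[C@@](COC(=O)c3ccccc3)(O)[C@H]1O2 | intermediate
10 | [(1S,2S,3R)-3-(benzoyloxy)-1,2-dihydroxycyclohex-4-en-1-yl]methyl benzoate | O[C@H]1[C@H](OC(=O)c2ccccc2)C=CC[C@]1(O)COC(=O)c1ccccc1 | intermediate
11 | [(1S,2S,3R)-2-acetoxy-3-(benzoyloxy)-1-hydroxycyclohex-4-en-1-yl]methyl benzoate | CC(=O)O[C@H]1[C@H](OC(=O)c2ccccc2)C=CC[C@]1(O)COC(=O)c1ccccc1 | intermediate
12 | [(1R,2S,3R,6S)-2-acetoxy-3-(benzoyloxy)-1,6-dihydroxycyclohex-4-en-1-yl]methyl benzoate (HY-N2634) | CC(=O)O[C@H]1[C@H](OC(=O)c2ccccc2)C=C[C@H](O)[C@]1(O)COC(=O)c1ccccc1 | target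

Total step count: 7. The one-flask condensation of N-tosyl-(R)-tryptophan with BuB(OH)2 that makes the catalyst is not counted, since it puts no atoms into the target.
Longest linear sequence: 7 (1 to 12).

Steps most likely to fail

Risk 1 (step 5, the one step beyond known chemistry). Several things may go wrong:
- The non-benzylic C5–O bond may resist insertion of monovalent rhodium.
- Benzoate may bind the metal and stall turnover.
- Insertion may stray to the C2–O bond.
- The C3 benzoyl group may wander to the free C2 hydroxyl in the amine buffer.

The fallback uses known chemistry and sets out from 9. The bridge is opened with 4-methoxyphenol instead of benzoic acid, since phenols are established nucleophiles for non-benzo-fused 7-oxabicyclo[2.2.1]heptenes under [Rh(cod)Cl]2/PPF-PtBu2/Bu4NI (THF or tetrahydropyran, 80–100 °C). This gives the trans C3 4-methoxyphenyl ether F1. Ac2O/pyridine then caps the C2 hydroxyl to give the ether acetate F2. (NH4)2Ce(NO3)6 in MeCN–H2O at 0 °C strips the aryl group oxidatively to give the C3 alcohol F3. BzCl/pyridine at 0 °C, applied at once to forestall acetyl migration, returns to the route at 11.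

Risk 2 (step 7). The ene reaction may be sluggish on an alkene depleted by the allylic benzoate. The new alcohol may be oxidised further. Facial selectivity may erode if the minor half-chair reacts.

The fallback sets out from 11. C6 is taken deliberately all the way to the ketone with CrO3/3,5-dimethylpyrazole (CH2Cl2, −20 °C), which gives the 4-en-6-one F4. The stereocentre is then set in a separate hydroxyl-directed reduction with Me4NBH(OAc)3 (MeCN–AcOH, −20 °C). Boron binds to the axial C1 hydroxyl and hands hydride to the same face of C6=O, so the new hydroxyl is trans to C1–OH and the route is rejoined at 12.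

Risk 3 (step 4). Attack at the endo methylene may be slowed by the bicyclic framework. Acid-assisted ionisation at C1 may compete. Long heating invites cycloreversion.

The fallback sets out from 7. The oxirane is opened with the smaller hydroxide ion (KOH, DMSO–H2O, 60 °C) to the primary/tertiary diol F5. Only its primary hydroxyl is benzoylated (BzCl 1.0 equiv, pyridine, CH2Cl2, −20 °C), which returns to the route at 9.

Further compounds
F1 | step 5 | [(1S,2S,3R)-1,2-dihydroxy-3-(4-methoxyphenoxy)cyclohex-4-en-1-yl]methyl benzoate | O[C@H]1[C@H](Oc2ccc(OC)cc2)C=CC[C@]1(O)COC(=O)c1ccccc1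
F2 | step 5 | [(1S,2S,3R)-2-acetoxy-1-hydroxy-3-(4-methoxyphenoxy)cyclohex-4-en-1-yl]methyl benzoate | CC(=O)O[C@H]1[C@H](Oc2ccc(OC)cc2)C=CC[C@]1(O)COC(=O)c1ccccc1
F3 | step 5 | [(1S,2S,3R)-2-acetoxy-1,3-dihydroxycyclohex-4-en-1-yl]methyl benzoate | CC(=O)O[C@H]1[C@H](O)C=CC[C@]1(O)COC(=O)c1ccccc1
F4 | step 7 | [(1S,2S,3R)-2-acetoxy-3-(benzoyloxy)-1-hydroxy-6-oxocyclohex-4-en-1-yl]methyl benzoate | CC(=O)O[C@H]1[C@H](OC(=O)c2ccccc2)C=CC(=O)[C@]1(O)COC(=O)c1ccccc1
F5 | step 4 | (1S,2S,4S)-2-(hydroxymethyl)-7-oxabicyclo[2.2.1]hept-5-en-2-ol | C1=C[C@@H]2C[C@@](CO)(O)[C@H]1O2
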